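## Retrosynthetic overview

- **Feature.** Ring A is the carbocycle C4a–C5–C6–C7–C8–C8a and ring B is the pyridone N1–C2–C3–C4–C4a–C8a. The pair C8a/N1–OMe is a masked cyclohexanone O-methyl oxime, and C4(=O)–C3–C2–CH2O is a masked 4-oxygenated but-2-ynoyl chain. Ring B therefore lacks only the N1–C2 bond, and C3 is the one position left free for a handle.
- **Late disconnections.** O–Si is cleaved with fluoride. C3–OMe comes from copper-catalysed coupling of a C3 iodide with methanol.
- **Key disconnection.** N1–C2 and C3–I are made together by ICl-triggered closure of the oxime-ether ynone.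
- **Precursor.** A three-component coupling on cyclohexenone forms C5–octyl by asymmetric conjugate addition (the only stereocentre) and C4a–C4 by aldol trapping with a silyloxy ynal. Oximation at C8a and oxidation at C4 follow.
- **Ring order.** Ring A is bought; ring B is closed in the key step.

Key step: step 5

Assumption: the ligand antipode that leads to the (R)-configured enolate 6 is fixed by a test run with protic quench; both antipodes of the ferrocenyl diphosphine are commercial.

## Route

Step 1
Reactants: 1 tert-butyldimethyl(prop-2-yn-1-yloxy)silane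
Product: 3 4-(tert-butyldimethylsilyloxy)but-2-ynal, via lithium acetylide 2 (not isolated)
Conditions: n-BuLi, THF, −78 °C; DMF, −78 to 0 °C; inverse quench into aq KH2PO4/MTBE, 0 °C
Reagents that add atoms: N,N-dimethylformamide, CN(C)C=O
Why: Formylation of a lithium acetylide with DMF is the standard entry to ynals, the buffered inverse quench keeps the released amine from adding to the ynal, and the oxygen is carried as a silyl ether because fluoride removes it at the end without endangering N1–O (at risk under hydrogenolysis) or the C3 methoxy group beside C4=O (at risk of chelation-assisted cleavage by boron halides).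

Step 2
Reactants: 4 cyclohex-2-en-1-one, 5 octylmagnesium bromide, 3 4-(tert-butyldimethylsilyloxy)but-2-ynal
Product: 7 (2R,3R)-2-[4-(tert-butyldimethylsilyloxy)-1-hydroxybut-2-yn-1-yl]-3-octylcyclohexan-1-one (2,3-trans; both carbinol epimers), via bromomagnesium enolate 6 (not isolated)
Conditions: CuBr·SMe2 (5 mol %), 1-[α-(dimethylamino)-2-(diphenylphosphino)benzyl]-2-(diphenylphosphino)ferrocene (TaniaPhos, 6 mol %), Et2O, 0 °C, slow addition of 5 (1.1 equiv) to 4; then −78 °C, 3 (1.3 equiv)
Reagents that add atoms: none
Why: Copper-catalysed enantioselective conjugate addition of a linear alkyl Grignard reagent to a cyclic enone sets the future C5 (the chiral diphosphine chooses the enone face, giving R), and the regiodefined enolate 6 is trapped in a tandem aldol addition at the carbonyl of the non-enolisable ynal from the face away from the octyl group (2,3-trans), while the uncontrolled carbinol centre is erased in step 4.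

Step 3
Reactants: 7 (2R,3R)-2-[4-(tert-butyldimethylsilyloxy)-1-hydroxybut-2-yn-1-yl]-3-octylcyclohexan-1-one, 8 O-methylhydroxylamine hydrochloride
Product: 9 (1E,2S,3R)-2-[4-(tert-butyldimethylsilyloxy)-1-hydroxybut-2-yn-1-yl]-3-octylcyclohexan-1-one O-methyl oxime
Conditions: 8 (2 equiv), NaOAc (2 equiv), MeOH, rt
Reagents that add atoms: none
Why: Oxime-ether condensation under acetate buffer is mild enough to avoid retro-aldol cleavage, dehydration and desilylation, the alkyne is not yet a Michael acceptor at the alcohol oxidation level, and allylic strain with the C2 branch places the methoxy group on the CH2 side (E geometry).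

Step 4
Reactants: 9 (1E,2S,3R)-2-[4-(tert-butyldimethylsilyloxy)-1-hydroxybut-2-yn-1-yl]-3-octylcyclohexan-1-one O-methyl oxime
Product: 10 (1E,2S,3R)-2-[4-(tert-butyldimethylsilyloxy)but-2-ynoyl]-3-octylcyclohexan-1-one O-methyl oxime
Conditions: Dess–Martin periodinane (1.3 equiv), CH2Cl2, 0 °C; used at once
Reagents that add atoms: none
Why: Dess–Martin oxidation turns secondary propargylic alcohols into ynones under near-neutral conditions, leaves the oxime ether, alkyne and silyl ether alone, merges both carbinol epimers into one ketone, and unmasks the acceptor only after the nitrogen is already bound as C=N.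

Step 5
Reactants: 10 (1E,2S,3R)-2-[4-(tert-butyldimethylsilyloxy)but-2-ynoyl]-3-octylcyclohexan-1-one O-methyl oxime
Product: 12 (R)-2-[(tert-butyldimethylsilyloxy)methyl]-3-iodo-1-methoxy-5-octyl-5,6,7,8-tetrahydroquinolin-4(1H)-one, via N-methoxyiminium chloride 11 (not isolated)
Conditions: ICl (1.2 equiv), NaHCO3 (3 equiv), CH2Cl2, −78 to 0 °C, dark
Reagents that add atoms: iodine monochloride, ClI
Why: Proposed new method: ICl polarises the C2≡C3 triple bond of 10 as an iodonium-type complex, the sp2 lone pair of the oxime-ether nitrogen bonds to C2 while iodine stays on C3, and the N-methoxyiminium chloride 11 hands its C4a proton (α to both C4=O and C8a=N+) to NaHCO3 faster than chloride can attack the O-methyl group, which leaves the neutral cross-conjugated 4-pyridone. The closest known reaction types are the ICl cyclisation of 2-methoxyaryl and 2-(dimethylamino)aryl ynones to 3-iodochromones and 3-iodo-4-quinolones and the halocyclisation of 2-alkynylbenzaldehyde oximes and imines through nitrogen; new here is a ketone O-methyl oxime as the nucleophile toward an ynone with the N–OCH3 group retained. Ring B (N1, C2, C3, C4, C4a, C8a), the only ring formed, closes 6-endo-dig. No stereocentre is made: C4a turns sp2, so its configuration in 10 does not matter, and C5 bears no acidic hydrogen and stays R. The step needs attack of nitrogen at C2 in preference to 5-exo attack at C3, to iodination at C4a and to iodine-free conjugate addition; the ynone polarisation places the electrophilic character on C2, the E geometry turns the nitrogen lone pair toward the acyl chain and the methoxy oxygen away from it, and a fast electrophile at −78 °C on freshly made 10 outruns tautomerisation. Tautomerisation of 10 to its enamine form (which also interconverts any Z oxime ether) or prior addition of ICl across the triple bond would not divert the material, since both paths end in the same N1–C2 closure.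

Step 6
Reactants: 12 (R)-2-[(tert-butyldimethylsilyloxy)methyl]-3-iodo-1-methoxy-5-octyl-5,6,7,8-tetrahydroquinolin-4(1H)-one
Product: 13 (R)-2-[(tert-butyldimethylsilyloxy)methyl]-1,3-dimethoxy-5-octyl-5,6,7,8-tetrahydroquinolin-4(1H)-one
Conditions: CuI (20 mol %), 1,10-phenanthroline (40 mol %), Cs2CO3 (2 equiv), MeOH, 80 °C, sealed tube, Ar
Reagents that add atoms: methanol, CO
Why: Ullmann-type copper-catalysed C–O coupling of a heteroaryl iodide with methanol exchanges iodine for methoxy at the only halogenated position, carbonate in place of a large excess of methoxide limits SN2 attack on the N–O–CH3 methyl group, C5–H sits on C4a (α to the carbonyl) and is not vinylogously acidic so the stereocentre holds, and any silyl ether lost here only delivers 14 early.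

Step 7
Reactants: 13 (R)-2-[(tert-butyldimethylsilyloxy)methyl]-1,3-dimethoxy-5-octyl-5,6,7,8-tetrahydroquinolin-4(1H)-one
Product: 14 (R)-2-(hydroxymethyl)-1,3-dimethoxy-5-octyl-5,6,7,8-tetrahydroquinolin-4(1H)-one
Conditions: HF·pyridine, THF, 0 °C to rt
Reagents that add atoms: none
Why: Fluoride-induced desilylation of the primary TBS ether is driven by Si–F bond formation and affects neither the N-methoxy group, the C3 methyl ether, the pyridone nor C5.

## Compound list

1 | tert-butyldimethyl(prop-2-yn-1-yloxy)silane | C#CCO[Si](C)(C)C(C)(C)C | starting material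
2 | [3-(tert-butyldimethylsilyloxy)prop-1-yn-1-yl]lithium | [Li]C#CCO[Si](C)(C)C(C)(C)C | intermediate
3 | 4-(tert-butyldimethylsilyloxy)but-2-ynal | O=CC#CCO[Si](C)(C)C(C)(C)C | intermediate
4 | cyclohex-2-en-1-one | O=C1C=CCCC1 | starting material
5 | octylmagnesium bromide | CCCCCCCC[Mg]Br | starting material
6 | bromomagnesium (R)-3-octylcyclohex-1-en-1-olate | CCCCCCCC[C@@H]1CCCC(O[Mg]Br)=C1 | intermediate
7 | (2R,3R)-2-[4-(tert-butyldimethylsilyloxy)-1-hydroxybut-2-yn-1-yl]-3-octylcyclohexan-1-one, both carbinol epimers | CCCCCCCC[C@@H]1CCCC(=O)[C@H]1C(O)C#CCO[Si](C)(C)C(C)(C)C | intermediate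
8 | O-methylhydroxylamine hydrochloride | CON.Cl | starting material
9 | (1E,2S,3R)-2-[4-(tert-butyldimethylsilyloxy)-1-hydroxybut-2-yn-1-yl]-3-octylcyclohexan-1-one O-methyl oxime, both carbinol epimers | CCCCCCCC[C@@H]1CCC/C(=N\OC)[C@H]1C(O)C#CCO[Si](C)(C)C(C)(C)C | intermediate
10 | (1E,2S,3R)-2-[4-(tert-butyldimethylsilyloxy)but-2-ynoyl]-3-octylcyclohexan-1-one O-methyl oxime | CCCCCCCC[C@@H]1CCC/C(=N\OC)[C@H]1C(=O)C#CCO[Si](C)(C)C(C)(C)C | intermediate
11 | (4aS,5R)-2-[(tert-butyldimethylsilyloxy)methyl]-3-iodo-1-methoxy-5-octyl-4-oxo-4,4a,5,6,7,8-hexahydroquinolin-1-ium chloride | CCCCCCCC[C@@H]1CCCC2=[N+](OC)C(CO[Si](C)(C)C(C)(C)C)=C(I)C(=O)[C@@H]12.[Cl-] | intermediate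
12 | (R)-2-[(tert-butyldimethylsilyloxy)methyl]-3-iodo-1-methoxy-5-octyl-5,6,7,8-tetrahydroquinolin-4(1H)-one | CCCCCCCC[C@@H]1CCCc2c1c(=O)c(I)c(CO[Si](C)(C)C(C)(C)C)n2OC | intermediate
13 | (R)-2-[(tert-butyldimethylsilyloxy)methyl]-1,3-dimethoxy-5-octyl-5,6,7,8-tetrahydroquinolin-4(1H)-one | CCCCCCCC[C@@H]1CCCc2c1c(=O)c(OC)c(CO[Si](C)(C)C(C)(C)C)n2OC | intermediate
14 | (R)-2-(hydroxymethyl)-1,3-dimethoxy-5-octyl-5,6,7,8-tetrahydroquinolin-4(1H)-one | CCCCCCCC[C@@H]1CCCc2c1c(=O)c(OC)c(CO)n2OC | target

## Step count and risks

Total step count: 7.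
Longest linear sequence: 7 (1 → 3 → 7 → 9 → 10 → 12 → 13 → 14). Counted from 4 it is 6.

**Step 5.**
- The ring closure may lose out to electrophilic iodination at C4a through an enol or enamine tautomer.
- It may also lose out to plain addition of ICl across the triple bond.
- The weakly basic oxime-ether nitrogen may react too slowly.

The fallback uses known chemistry and takes ring closure and iodination apart. It sets out from 10, which is warmed with Et3N in EtOH. The enamine tautomer then adds to the ynone in a 6-endo-dig aza-Michael reaction. This is the reaction type that turns 2-aminoaryl ynones into 4-quinolones and enaminone ynones into 4-pyridones. The product is (R)-2-[(tert-butyldimethylsilyloxy)methyl]-1-methoxy-5-octyl-5,6,7,8-tetrahydroquinolin-4(1H)-one F1. Electrophilic iodination with NIS in MeCN at C3, the only free ring position, comes back to the route at 12.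

**Step 6.**
- Oxidative addition may be slow at an iodide flanked on both sides.
- Hydrodeiodination may compete.
- The hot basic medium may strip the N-methoxy methyl group by nucleophilic attack, or by base-induced loss of formaldehyde.

The fallback replaces C–O coupling by metalation, borylation, oxidation and alkylation, and sets out from 12.
1. Iodine–magnesium exchange with i-PrMgCl·LiCl (THF, −40 °C) gives the 3-chloromagnesio pyridone F2.
2. B(OMe)3 converts it into the C3 dimethyl boronate F3.
3. H2O2/NaOH in the same flask gives the 3-hydroxy-4-pyridone F4.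
4. O-Methylation of this acidic hydroxyl (MeI, K2CO3, acetone) comes back to the route at 13.

**Step 2.**
- Uncatalysed background 1,4- or 1,2-addition may erode enantiopurity.
- Residual Grignard reagent may consume the ynal.
- The magnesium aldolate may revert on warming.

The fallback separates the two bond formations and sets out from 4 and 5 through enolate 6. The enolate is silylated (TMSCl, Et3N, DMPU, −78 °C to rt), and (R)-trimethyl[(3-octylcyclohex-1-en-1-yl)oxy]silane F5 is isolated. This allows the conjugate addition to be optimised and assayed on its own. An irreversible Mukaiyama aldol addition of F5 to 3 (BF3·OEt2, CH2Cl2, −78 °C), again anti to the octyl group, comes back to the route at 7.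

## Further compounds

F1 | step 5 | (R)-2-[(tert-butyldimethylsilyloxy)methyl]-1-methoxy-5-octyl-5,6,7,8-tetrahydroquinolin-4(1H)-one | CCCCCCCC[C@@H]1CCCc2c1c(=O)cc(CO[Si](C)(C)C(C)(C)C)n2OC
F2 | step 6 | (R)-2-[(tert-butyldimethylsilyloxy)methyl]-3-(chloromagnesio)-1-methoxy-5-octyl-5,6,7,8-tetrahydroquinolin-4(1H)-one | CCCCCCCC[C@@H]1CCCc2c1c(=O)c([Mg]Cl)c(CO[Si](C)(C)C(C)(C)C)n2OC
F3 | step 6 | dimethyl {(R)-2-[(tert-butyldimethylsilyloxy)methyl]-1-methoxy-5-octyl-4-oxo-1,4,5,6,7,8-hexahydroquinolin-3-yl}boronate | CCCCCCCC[C@@H]1CCCc2c1c(=O)c(B(OC)OC)c(CO[Si](C)(C)C(C)(C)C)n2OC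
F4 | step 6 | (R)-2-[(tert-butyldimethylsilyloxy)methyl]-3-hydroxy-1-methoxy-5-octyl-5,6,7,8-tetrahydroquinolin-4(1H)-one | CCCCCCCC[C@@H]1CCCc2c1c(=O)c(O)c(CO[Si](C)(C)C(C)(C)C)n2OC
F5 | step 2 | (R)-trimethyl[(3-octylcyclohex-1-en-1-yl)oxy]silane | CCCCCCCC[C@@H]1CCCC(O[Si](C)(C)C)=C1
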